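**Retrosynthetic overview** (germacrane locants C1–C15 of the target are used for all compounds)
1. Endgame: the C15 silyl ether is cleaved last; the 8β-methacrylate is installed by Mitsunobu inversion of an 8α-carbinol.
2. Key disconnection C7–C8: the lactone ring O–C12(=O)–C11(=C13H2)–C7–C6 is traced back to a 3-(bromomethyl)butenolide (C7=C11, C13–Br), so that C7 becomes the γ-terminus of an allylchromium and the neighbouring oxygenated C8 becomes an aldehyde. This α-methylene-γ-butyrolactone with its γ-carbon C7 next to the C8 carbinol is the feature that makes the ring-closing allylation possible; the cis C4=C5 alkene and the trans C1–C10 epoxide fold the chain.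
3. The butenolide comes from ring-closing metathesis of a C6 2-(bromomethyl)acrylate; the C3–C4 bond from a Ni/Cr coupling of a (Z)-alkenyl iodide (C4–C7, C15) with a β,γ-epoxy aldehyde (C1–C3, C8–C10, C14).
4. Iodide: silyl propargyl ether + acrolein, lipase resolution, hydroxyl-directed hydroalumination/iodination. Aldehyde: but-3-yn-1-ol, carboalumination/ethylene oxide, Shi epoxidation.
5. Order of ring formation: epoxide (step 7), butenolide (step 13), ten-membered carbocycle (step 16).

Key step: step 16

Assumption: the ring-closing chromium allylation is taken to follow the usual chair transition state with C9 pseudoequatorial, which gives the 8S (8α) carbinol; C8 is therefore inverted in step 17. Should the ring constraint deliver the 8R carbinol instead, step 17 would be replaced by plain acylation with methacrylic anhydride.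

**Route**

Step 1
Reactants: 1 tert-butyldimethyl(prop-2-yn-1-yloxy)silane; 2 acrolein
Product: 4 rac-6-[(tert-butyldimethylsilyl)oxy]hex-1-en-4-yn-3-ol, via lithium acetylide 3 (not isolated)
Conditions: n-BuLi, THF, −78 °C; then 2, −78 °C; aq NH4Cl
Reagents that add atoms: none
Why: 1,2-addition of a lithium acetylide to an enal at low temperature should give the racemic alkynyl vinyl carbinol (future C6) in one step.

Step 2
Reactants: 4 rac-6-[(tert-butyldimethylsilyl)oxy]hex-1-en-4-yn-3-ol
Product: 5 (3S)-6-[(tert-butyldimethylsilyl)oxy]hex-1-en-4-yn-3-ol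
Conditions: Burkholderia cepacia lipase (Amano PS), vinyl acetate, hexane, 30 °C, to about half conversion; chromatography
Reagents that add atoms: none
Why: lipase-catalysed kinetic resolution by transesterification, in which by Kazlauskas' rule the R carbinol (large alkynyl arm, small vinyl arm) should be acetylated and the S carbinol, which has the spatial arrangement of C6 in the target, recovered.

Step 3
Reactants: 5 (3S)-6-[(tert-butyldimethylsilyl)oxy]hex-1-en-4-yn-3-ol
Product: 7 (3S,4Z)-6-[(tert-butyldimethylsilyl)oxy]-5-iodohexa-1,4-dien-3-ol, via cyclic alkenylalanate 6 (not isolated)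
Conditions: NaAlH2(OCH2CH2OMe)2, THF, 0 °C; then I2, −78 → 0 °C
Reagents that add atoms: iodine, II
Why: hydroxyl-directed trans-hydroalumination of the propargylic alcohol (hydride to C5, aluminium to C4 in a five-membered alanate) followed by iodinolysis with retention should place iodine on C4 cis to C6, fixing the geometry that becomes the cis C4=C5 alkene.

Step 4
Reactants: 7 (3S,4Z)-6-[(tert-butyldimethylsilyl)oxy]-5-iodohexa-1,4-dien-3-ol
Product: 8 (3S,4Z)-6-[(tert-butyldimethylsilyl)oxy]-5-iodo-3-[(triethylsilyl)oxy]hexa-1,4-diene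
Conditions: TESCl, imidazole, CH2Cl2, 0 °C
Reagents that add atoms: chlorotriethylsilane, CC[Si](Cl)(CC)CC
Why: standard silylation masks the C6 hydroxyl with a group that can later be removed in the presence of the primary tert-butyldimethylsilyl ether.

Step 5
Reactants: 9 but-3-yn-1-ol
Product: 10 1-[(but-3-yn-1-yloxy)methyl]-4-methoxybenzene
Conditions: NaH, 4-methoxybenzyl chloride, n-Bu4NI (cat.), THF/DMF, 0 °C → rt
Reagents that add atoms: 4-methoxybenzyl chloride, COc1ccc(CCl)cc1
Why: Williamson etherification of the alkoxide, which forms in preference to the acetylide, protects the future C8 oxygen with a group removable under neutral oxidative conditions.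

Step 6
Reactants: 10 1-[(but-3-yn-1-yloxy)methyl]-4-methoxybenzene
Product: 13 (3E)-6-[(4-methoxybenzyl)oxy]-4-methylhex-3-en-1-ol, via alkenylalane 11 (not isolated), via lithium alanate 12 (not isolated)
Conditions: Me3Al, Cp2ZrCl2 (cat.), CH2Cl2, 0 °C → rt; then n-BuLi, hexane/THF, −30 °C; ethylene oxide, −30 °C → rt
Reagents that add atoms: trimethylaluminium, C[Al](C)C; ethylene oxide, C1CO1
Why: Negishi zirconium-catalysed syn-carboalumination of the terminal alkyne (methyl to the internal carbon) and opening of ethylene oxide by the derived alanate with retention should give the E C1=C10 alkene with C2 trans to C9.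

Step 7
Reactants: 13 (3E)-6-[(4-methoxybenzyl)oxy]-4-methylhex-3-en-1-ol
Product: 14 2-[(2R,3R)-3-{2-[(4-methoxybenzyl)oxy]ethyl}-3-methyloxiran-2-yl]ethan-1-ol
Conditions: D-fructose-derived Shi ketone (0.3 equiv), KHSO5 (as 2KHSO5·KHSO4·K2SO4), K2CO3, n-Bu4NHSO4, MeCN/dimethoxymethane/aq borate buffer pH 10.5, 0 °C
Reagents that add atoms: potassium peroxymonosulfate, [K+].[O-]S(=O)(=O)OO
Why: Shi asymmetric epoxidation of an E-trisubstituted alkene through the spiro transition state of the chiral dioxirane should give the (R,R)-epoxide, which is the (1R,10R) trans-epoxide of the target, under reagent control.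

Step 8
Reactants: 14 2-[(2R,3R)-3-{2-[(4-methoxybenzyl)oxy]ethyl}-3-methyloxiran-2-yl]ethan-1-ol
Product: 15 2-[(2R,3R)-3-{2-[(4-methoxybenzyl)oxy]ethyl}-3-methyloxiran-2-yl]acetaldehyde
Conditions: Dess–Martin periodinane, NaHCO3, CH2Cl2, 0 °C; used at once
Reagents that add atoms: none
Why: buffered, non-basic Dess–Martin oxidation should give the β,γ-epoxy aldehyde (C3) without E1cB opening of the epoxide.

Step 9
Reactants: 8 (3S,4Z)-6-[(tert-butyldimethylsilyl)oxy]-5-iodo-3-[(triethylsilyl)oxy]hexa-1,4-diene; 15 2-[(2R,3R)-3-{2-[(4-methoxybenzyl)oxy]ethyl}-3-methyloxiran-2-yl]acetaldehyde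
Product: 17 (3S)-carbinol of the coupled C8–C7 chain, via alkenylchromium dichloride 16 (not isolated)
Conditions: CrCl2 (4 equiv), NiCl2 (2 mol %), chiral N-[2-(4-isopropyl-4,5-dihydrooxazol-2-yl)-6-methylphenyl]methanesulfonamide, Et3N, THF, rt
Reagents that add atoms: none
Why: Nozaki–Hiyama–Kishi alkenylation, in which zerovalent nickel inserts into the C–I bond with retention, transmetallation gives the alkenyl–trivalent chromium species 16 and its addition to the aldehyde inside the chiral sulfonamide–oxazoline chromium complex should set C3 under reagent control (the ligand antipode that gives 3S is used, the substrate stereocentres being remote), leaving C3 cis to C6 on the alkene.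

Step 10
Reactants: 17 (3S)-carbinol of the coupled C8–C7 chain
Product: 18 (3S)-acetate of the coupled chain
Conditions: Ac2O, DMAP (cat.), pyridine, CH2Cl2, 0 °C → rt
Reagents that add atoms: acetic anhydride, CC(=O)OC(C)=O
Why: standard acetylation installs the C3 acetate of the target with retention.

Step 11
Reactants: 18 (3S)-acetate of the coupled chain
Product: 19 C6 carbinol (3-acetate)
Conditions: HF·pyridine, pyridine, THF, 0 °C
Reagents that add atoms: none
Why: buffered fluoride should cleave the secondary triethylsilyl ether much faster than the primary tert-butyldimethylsilyl ether, and the non-basic medium avoids acetyl migration from O3 to O6 across the cis alkene.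

Step 12
Reactants: 19 C6 carbinol (3-acetate); 20 2-(bromomethyl)acrylic acid
Product: 21 C6 2-(bromomethyl)acrylate
Conditions: DCC, DMAP (5 mol %), CH2Cl2, −10 → 0 °C
Reagents that add atoms: none
Why: Steglich esterification at low temperature with little DMAP should acylate the C6 hydroxyl while leaving the allylic bromide intact.

Step 13
Reactants: 21 C6 2-(bromomethyl)acrylate
Product: 22 (6R)-3-(bromomethyl)butenolide with C8 PMB ether
Conditions: second-generation Grubbs catalyst (H2IMes)(PCy3)Cl2Ru=CHPh (5 mol %), toluene, 80 °C, argon sparge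
Reagents that add atoms: none
Why: ring-closing metathesis of an acrylate-type ester of an allylic alcohol, in which the catalyst loads on the monosubstituted vinyl group (C7) and closes onto the 1,1-disubstituted acrylate, should form the five-membered lactone ring (O, C12, C11, C7, C6) without touching the trisubstituted C4=C5 alkene or C6.

Step 14
Reactants: 22 (6R)-3-(bromomethyl)butenolide with C8 PMB ether
Product: 23 C8 primary alcohol
Conditions: DDQ, CH2Cl2/pH 7 phosphate buffer, 0 °C
Reagents that add atoms: none
Why: oxidative cleavage of the 4-methoxybenzyl ether under neutral conditions should spare the epoxide, acetate, silyl ether and allylic bromide.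

Step 15
Reactants: 23 C8 primary alcohol
Product: 24 C8 aldehyde (cyclisation precursor)
Conditions: Dess–Martin periodinane, NaHCO3, CH2Cl2, 0 °C; filtered and used at once
Reagents that add atoms: none
Why: buffered Dess–Martin oxidation should give the second β,γ-epoxy aldehyde without epoxide opening and without affecting the bromomethylbutenolide.

Step 16
Reactants: 24 C8 aldehyde (cyclisation precursor)
Product: 26 (1R,3S,6R,7R,8S,10R,4Z)-3-acetoxy-15-[(tert-butyldimethylsilyl)oxy]-1,10-epoxy-8-hydroxygermacra-4,11(13)-dien-12,6-olide, via allylchromium dichloride 25 (not isolated)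
Conditions: CrCl2 (10 equiv), THF, 2 mM, syringe-pump addition of 24 over 12 h, rt
Reagents that add atoms: none
Why: Two equivalents of CrCl2 reduce the allylic C13–Br bond of 24 to the allyl–trivalent chromium species 25, which adds through its γ-carbon C7 to the C8 aldehyde in a six-membered cyclic transition state (chromium bridging C13 and the carbonyl oxygen), moving the double bond from C7=C11 to C11=C13 and so delivering the α-methylene lactone in its final form. The closest known reactions are the Nozaki–Hiyama–Kishi (Barbier-type) additions of 3-(bromomethyl)furan-2(5H)-ones to aldehydes and chromium-mediated allylative closures of ten-membered germacranolide carbocycles. One ring is closed, the ten-membered carbocycle C1–C10, by intramolecular carbonyl allylation at C7–C8 with allylic transposition, the new bond being exocyclic to the lactone. C7 is set by attack anti to the C5 substituent on C6: the cis C4=C5 alkene, with H6 in its plane to avoid allylic strain, holds the tether over the H6 face of the butenolide, so the trans-fused lactone (7R) should result. C8 is set by the chair transition state of the ring-locked E-type allylchromium (C6 trans to C13) with C9 pseudoequatorial, which should give the anti carbinol 8S. The step needs γ- over α-attack (secured by the cyclic transition state), ring closure over oligomerisation (secured by high dilution, slow addition and the two turn elements, the cis alkene and the trans epoxide) and chemoselectivity (divalent chromium leaves the epoxide, acetate, lactone and silyl ether alone).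

Step 17
Reactants: 26 (1R,3S,6R,7R,8S,10R,4Z)-3-acetoxy-15-[(tert-butyldimethylsilyl)oxy]-1,10-epoxy-8-hydroxygermacra-4,11(13)-dien-12,6-olide; 27 methacrylic acid
Product: 28 (8R)-8-methacrylate of the 15-silyl ether
Conditions: PPh3, DIAD (betaine preformed), THF, 0 °C → rt, trace BHT
Reagents that add atoms: none
Why: Mitsunobu esterification should displace the activated 8α-oxygen by methacrylate in an SN2 process with inversion (8S → 8R), installing the ester and correcting C8 in one operation.

Step 18
Reactants: 28 (8R)-8-methacrylate of the 15-silyl ether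
Product: 29 CNP0319155.1
Conditions: HF·pyridine, pyridine, THF, 0 °C → rt
Reagents that add atoms: none
Why: buffered fluoride cleavage of the primary allylic silyl ether should free the C15 hydroxyl without opening the epoxide, adding to the two Michael acceptors or shifting the C3 acetate.

**Compound list**

1 | tert-butyldimethyl(prop-2-yn-1-yloxy)silane | C#CCO[Si](C)(C)C(C)(C)C | starting material
2 | acrolein (prop-2-enal) | C=CC=O | starting material
3 | lithium 3-[(tert-butyldimethylsilyl)oxy]prop-1-yn-1-ide | [Li]C#CCO[Si](C)(C)C(C)(C)C | intermediate (not isolated)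
4 | rac-6-[(tert-butyldimethylsilyl)oxy]hex-1-en-4-yn-3-ol | C=CC(O)C#CCO[Si](C)(C)C(C)(C)C | intermediate
5 | (3S)-6-[(tert-butyldimethylsilyl)oxy]hex-1-en-4-yn-3-ol | C=C[C@H](O)C#CCO[Si](C)(C)C(C)(C)C | intermediate
6 | sodium (5S)-3-{[(tert-butyldimethylsilyl)oxy]methyl}-2,2-bis(2-methoxyethoxy)-5-vinyl-2,5-dihydro-1,2-oxaluminol-2-uide (cyclic alkenylalanate) | [Na+].C=C[C@@H]1O[Al-](OCCOC)(OCCOC)C(CO[Si](C)(C)C(C)(C)C)=C1 | intermediate (not isolated)
7 | (3S,4Z)-6-[(tert-butyldimethylsilyl)oxy]-5-iodohexa-1,4-dien-3-ol | C=C[C@H](O)/C=C(\I)CO[Si](C)(C)C(C)(C)C | intermediate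
8 | (3S,4Z)-6-[(tert-butyldimethylsilyl)oxy]-5-iodo-3-[(triethylsilyl)oxy]hexa-1,4-diene | C=C[C@H](O[Si](CC)(CC)CC)/C=C(\I)CO[Si](C)(C)C(C)(C)C | intermediate
9 | but-3-yn-1-ol | C#CCCO | starting material
10 | 1-[(but-3-yn-1-yloxy)methyl]-4-methoxybenzene | C#CCCOCc1ccc(OC)cc1 | intermediate
11 | {(1E)-4-[(4-methoxybenzyl)oxy]-2-methylbut-1-en-1-yl}dimethylalane | C[Al](C)/C=C(\C)CCOCc1ccc(OC)cc1 | intermediate (not isolated)
12 | lithium butyl{(1E)-4-[(4-methoxybenzyl)oxy]-2-methylbut-1-en-1-yl}dimethylalanate | [Li+].CCCC[Al-](C)(C)/C=C(\C)CCOCc1ccc(OC)cc1 | intermediate (not isolated)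
13 | (3E)-6-[(4-methoxybenzyl)oxy]-4-methylhex-3-en-1-ol | OCC/C=C(\C)CCOCc1ccc(OC)cc1 | intermediate
14 | 2-[(2R,3R)-3-{2-[(4-methoxybenzyl)oxy]ethyl}-3-methyloxiran-2-yl]ethan-1-ol | COc1ccc(COCC[C@@]2(C)O[C@@H]2CCO)cc1 | intermediate
15 | 2-[(2R,3R)-3-{2-[(4-methoxybenzyl)oxy]ethyl}-3-methyloxiran-2-yl]acetaldehyde | COc1ccc(COCC[C@@]2(C)O[C@@H]2CC=O)cc1 | intermediate
16 | alkenylchromium dichloride derived from 8 (chromium in place of iodine on C4, same geometry; drawn without the chiral ligand) | C=C[C@H](O[Si](CC)(CC)CC)/C=C(\[Cr](Cl)Cl)CO[Si](C)(C)C(C)(C)C | intermediate (not isolated)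
17 | coupled chain PMBO–C8H2–C9H2–[(1R,10R)-epoxide C10(CH3)–O–C1H]–C2H2–(3S)-C3H(OH)–C4(CH2OTBS)=C5H–(6S)-C6H(OTES)–CH=CH2; 4Z (C3 cis to C6) | COc1ccc(COCC[C@@]2(C)O[C@@H]2C[C@H](O)/C(CO[Si](C)(C)C(C)(C)C)=C\[C@@H](O[Si](CC)(CC)CC)C=C)cc1 | intermediate
18 | 3-O-acetate of 17 | COc1ccc(COCC[C@@]2(C)O[C@@H]2C[C@H](OC(C)=O)/C(CO[Si](C)(C)C(C)(C)C)=C\[C@@H](O[Si](CC)(CC)CC)C=C)cc1 | intermediate
19 | 6-hydroxy compound (18 without the triethylsilyl group; 3S, 6S) | COc1ccc(COCC[C@@]2(C)O[C@@H]2C[C@H](OC(C)=O)/C(CO[Si](C)(C)C(C)(C)C)=C\[C@@H](O)C=C)cc1 | intermediate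
20 | 2-(bromomethyl)acrylic acid | C=C(CBr)C(=O)O | starting material
21 | 6-O-[2-(bromomethyl)acryloyl] ester of 19 | COc1ccc(COCC[C@@]2(C)O[C@@H]2C[C@H](OC(C)=O)/C(CO[Si](C)(C)C(C)(C)C)=C\[C@@H](OC(=O)C(=C)CBr)C=C)cc1 | intermediate
22 | (6R)-butenolide: 3-(bromomethyl)furan-2(5H)-one carrying at its C5 (= C6) the (Z)-C5=C4(CH2OTBS)–(3S)-C3H(OAc)–C2H2–(1R,10R)-epoxide–C9H2–C8H2OPMB chain | COc1ccc(COCC[C@@]2(C)O[C@@H]2C[C@H](OC(C)=O)/C(CO[Si](C)(C)C(C)(C)C)=C\[C@H]2OC(=O)C(CBr)=C2)cc1 | intermediate
23 | C8 primary alcohol (22 without the 4-methoxybenzyl group) | OCC[C@@]1(C)O[C@@H]1C[C@H](OC(C)=O)/C(CO[Si](C)(C)C(C)(C)C)=C\[C@H]1OC(=O)C(CBr)=C1 | intermediate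
24 | C8 aldehyde (7,8-seco precursor) | O=CC[C@@]1(C)O[C@@H]1C[C@H](OC(C)=O)/C(CO[Si](C)(C)C(C)(C)C)=C\[C@H]1OC(=O)C(CBr)=C1 | intermediate
25 | allylchromium dichloride derived from 24 (chromium on C13) | O=CC[C@@]1(C)O[C@@H]1C[C@H](OC(C)=O)/C(CO[Si](C)(C)C(C)(C)C)=C\[C@H]1OC(=O)C(C[Cr](Cl)Cl)=C1 | intermediate (not isolated)
26 | (1R,3S,6R,7R,8S,10R,4Z)-3-acetoxy-15-[(tert-butyldimethylsilyl)oxy]-1,10-epoxy-8-hydroxygermacra-4,11(13)-dien-12,6-olide | O[C@H]1C[C@@]2(C)O[C@@H]2C[C@H](OC(C)=O)/C(CO[Si](C)(C)C(C)(C)C)=C\[C@H]2OC(=O)C(=C)[C@@H]21 | intermediate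
27 | methacrylic acid | C=C(C)C(=O)O | starting material
28 | (1R,3S,6R,7R,8R,10R,4Z)-3-acetoxy-15-[(tert-butyldimethylsilyl)oxy]-1,10-epoxy-8-(methacryloyloxy)germacra-4,11(13)-dien-12,6-olide | C=C(C)C(=O)O[C@@H]1C[C@@]2(C)O[C@@H]2C[C@H](OC(C)=O)/C(CO[Si](C)(C)C(C)(C)C)=C\[C@H]2OC(=O)C(=C)[C@@H]21 | intermediate
29 | CNP0319155.1: (1R,3S,6R,7R,8R,10R,4Z)-3-acetoxy-1,10-epoxy-15-hydroxy-8-(methacryloyloxy)germacra-4,11(13)-dien-12,6-olide | C=C(C)C(=O)O[C@@H]1C[C@@]2(C)O[C@@H]2C[C@H](OC(C)=O)/C(CO)=C\[C@H]2OC(=O)C(=C)[C@@H]21 | target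

**Step count and risks**

Total step count: 18. Longest linear sequence: 14 steps (steps 5–8, then 9–18; the branch of steps 1–4 is equally long).

Steps most likely to fail:

1. Step 16. Intermolecular allylation (oligomerisation) may outrun ring closure, the β,γ-epoxy aldehyde may be reduced or opened on the chromium salts, or facial control at C7 may be lost. The fallback replaces the reductively generated allylchromium by an isolable allylboron reagent; it sets out from 23 and comes back at 26. The allylic bromide of 23 would be converted into the pinacol allylboronate F1 (B2pin2, Pd2(dba)3 cat., THF, rt; base-free, so the butenolide and the hindered allylic acetate should survive). F1 would be oxidised to the aldehyde F2 (Dess–Martin periodinane, NaHCO3). F2 would be heated in toluene at 2 mM (80 °C), so that a thermal intramolecular allylboration through the same closed chair gives the borate F3. Work-up with triethanolamine would release 26.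

2. Step 17. Elimination from the activated alcohol toward C7/C9, incomplete inversion at the hindered ring carbon, or addition of phosphine to the methylene lactone may intervene. The fallback separates activation from displacement; it sets out from 26 and comes back at 28. The carbinol would be converted into the mesylate F4 (MsCl, Et3N, CH2Cl2, −20 °C), and F4 displaced with inversion by caesium methacrylate (from 27 and Cs2CO3, 18-crown-6, toluene/DMF, 50 °C).

3. Step 9. Facial selectivity at the C3 aldehyde may be poor, because only the ligand controls it. The fallback makes the acylation stereoconvergent; it sets out from 8 and 15 and comes back at 18. The coupling would be run without the chiral ligand (CrCl2, NiCl2 cat., DMSO/THF, rt) and the C3 epimers separated. Carbinol 17 would go on through step 10, while the 3R epimer F5 would be converted into the same acetate 18 by Mitsunobu reaction with acetic acid (PPh3, DIAD, toluene, 0 °C), an SN2 inversion.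

**Further compounds**

F1 | step 16 | pinacol allylboronate alcohol (23 with 4,4,5,5-tetramethyl-1,3,2-dioxaborolan-2-yl in place of bromine on C13) | OCC[C@@]1(C)O[C@@H]1C[C@H](OC(C)=O)/C(CO[Si](C)(C)C(C)(C)C)=C\[C@H]1OC(=O)C(CB2OC(C)(C)C(C)(C)O2)=C1
F2 | step 16 | pinacol allylboronate aldehyde (C8 aldehyde of F1) | O=CC[C@@]1(C)O[C@@H]1C[C@H](OC(C)=O)/C(CO[Si](C)(C)C(C)(C)C)=C\[C@H]1OC(=O)C(CB2OC(C)(C)C(C)(C)O2)=C1
F3 | step 16 | 8-O-(pinacolatoboryl) ether of 26 | CC3(C)OB(O[C@H]1C[C@@]2(C)O[C@@H]2C[C@H](OC(C)=O)/C(CO[Si](C)(C)C(C)(C)C)=C\[C@H]2OC(=O)C(=C)[C@@H]21)OC3(C)C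
F4 | step 17 | (8S)-8-O-methanesulfonate of 26 | CS(=O)(=O)O[C@H]1C[C@@]2(C)O[C@@H]2C[C@H](OC(C)=O)/C(CO[Si](C)(C)C(C)(C)C)=C\[C@H]2OC(=O)C(=C)[C@@H]21
F5 | step 9 | (3R)-epimer of 17 | COc1ccc(COCC[C@@]2(C)O[C@@H]2C[C@@H](O)/C(CO[Si](C)(C)C(C)(C)C)=C\[C@@H](O[Si](CC)(CC)CC)C=C)cc1
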